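**Retrosynthetic overview**
1. Target 18 comes from its bis-TIPS ether 17 by fluoride desilylation; ring C of 17 is the last ring closed, at the C4–C4a bond.
2. 17 comes from the acyclic (R)-carbinol 14 by a phenonium 1,2-aryl shift/Friedel–Crafts cascade: ring B moves from C4 to C3 with inversion, and C4a of ring A opens the spirocyclopropane at C4.
3. Enabling feature: ring B carries oxygen at C2' and C4' (ortho and para to C1'), which stabilises the spiro[2.5]octadienyl cation; ring A is phloroglucinol-type, with C4a ortho/ortho/para to O1, 5-OMe and 7-O, and the 7-OTIPS group shields C8.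
4. 14 comes from epoxide 8 and Grignard reagent 13. 8 is made from 5-methoxyresorcinol 1 and (R)-glycidyl nosylate 7; bromochromene 12 is made from 4-bromoresorcinol 9.
5. Ring order: rings A and B are bought as arenes 1 and 9, the pyran ring on ring B is closed by a propargyl Claisen cascade, and ring C is closed last.

Key step: step 10

Remark: numbering follows the isoflavan skeleton (O1, C2, C3, C4, C4a–C8a; ring B C1'–C6'); the stereocentre C3 of the target is R (C2 > C1' > C4 > H). Compounds 1, 7 and 9 are taken as commercial.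

**Step 1**
Reactants: 1 5-methoxyresorcinol
Product: 2 1-methoxy-3,5-bis(triisopropylsilyloxy)benzene
Conditions: TIPSCl (2.3 equiv), imidazole, DMF, rt
Reagents that add atoms: triisopropylsilyl chloride, CC(C)[Si](Cl)(C(C)C)C(C)C
Why: Exhaustive O-silylation of the symmetric diol (silyl ether formation) keeps the ring symmetric, so no statistical step is needed.

**Step 2**
Reactants: 2 1-methoxy-3,5-bis(triisopropylsilyloxy)benzene
Product: 3 2-bromo-1-methoxy-3,5-bis(triisopropylsilyloxy)benzene
Conditions: NBS (1.0 equiv), MeCN/CH2Cl2, 0 °C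
Reagents that add atoms: N-bromosuccinimide, O=C1CCC(=O)N1Br
Why: Electrophilic aromatic bromination should take one of the two equivalent positions ortho to OMe, because the third position lies between two bulky OTIPS groups.

**Step 3**
Reactants: 3 2-bromo-1-methoxy-3,5-bis(triisopropylsilyloxy)benzene
Product: 5 1-methoxy-2-(3-methylbut-2-en-1-yl)-3,5-bis(triisopropylsilyloxy)benzene, via aryllithium 4 (not isolated)
Conditions: n-BuLi, THF, −78 °C; then CuBr·SMe2 (10 mol%), prenyl bromide, −78 → −20 °C
Reagents that add atoms: prenyl bromide (1-bromo-3-methylbut-2-ene), CC(C)=CCBr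
Why: Bromine–lithium exchange followed by copper-catalysed SN2 allylation should place the prenyl group at the carbon that becomes C6, with α-attack favoured at the primary terminus of prenyl bromide.

**Step 4**
Reactants: 5 1-methoxy-2-(3-methylbut-2-en-1-yl)-3,5-bis(triisopropylsilyloxy)benzene
Product: 6 3-methoxy-4-(3-methylbut-2-en-1-yl)-5-(triisopropylsilyloxy)phenol
Conditions: TBAF (1.0 equiv), AcOH (1.0 equiv), THF, −20 °C
Reagents that add atoms: none
Why: Selective fluoride desilylation should cleave the aryl silyl ether flanked by two hydrogens (para to prenyl) faster than the one next to the prenyl group.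

**Step 5**
Reactants: 6 3-methoxy-4-(3-methylbut-2-en-1-yl)-5-(triisopropylsilyloxy)phenol; 7 (R)-glycidyl 3-nitrobenzenesulfonate
Product: 8 (2R)-2-{[3-methoxy-4-(3-methylbut-2-en-1-yl)-5-(triisopropylsilyloxy)phenoxy]methyl}oxirane
Conditions: K2CO3, acetone, 50 °C
Reagents that add atoms: none
Why: Williamson etherification by direct SN2 displacement of the nosylate at the CH2 carbon leaves the glycidyl stereocentre untouched, so the R configuration of 7 is carried into 8.

**Step 6**
Reactants: 9 4-bromoresorcinol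
Product: 10 2-bromo-5-(triisopropylsilyloxy)phenol
Conditions: TIPSCl (1.05 equiv), imidazole, CH2Cl2, 0 °C
Reagents that add atoms: triisopropylsilyl chloride, CC(C)[Si](Cl)(C(C)C)C(C)C
Why: Sterically controlled mono-silylation should take the hydroxyl para to bromine, leaving the hindered hydroxyl ortho to bromine free.

**Step 7**
Reactants: 10 2-bromo-5-(triisopropylsilyloxy)phenol
Product: 11 1-bromo-2-[(2-methylbut-3-yn-2-yl)oxy]-4-(triisopropylsilyloxy)benzene
Conditions: 3-chloro-3-methylbut-1-yne, DBU, CuCl2 (1 mol%), MeCN, 0 °C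
Reagents that add atoms: 3-chloro-3-methylbut-1-yne, CC(C)(Cl)C#C
Why: Copper-catalysed propargylic etherification of a phenol with a tertiary propargyl chloride is the standard entry to 1,1-dimethylpropargyl aryl ethers.

**Step 8**
Reactants: 11 1-bromo-2-[(2-methylbut-3-yn-2-yl)oxy]-4-(triisopropylsilyloxy)benzene
Product: 12 8-bromo-2,2-dimethyl-5-(triisopropylsilyloxy)-2H-chromene
Conditions: N,N-diethylaniline, 180 °C
Reagents that add atoms: none
Why: Aromatic propargyl Claisen rearrangement, 1,5-hydrogen shift and oxa-6π electrocyclisation give the 2,2-dimethylchromene, and the ring can only close onto the carbon between the two oxygens because the other ortho position carries bromine.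

**Step 9**
Reactants: 12 8-bromo-2,2-dimethyl-5-(triisopropylsilyloxy)-2H-chromene; 8 (2R)-2-{[3-methoxy-4-(3-methylbut-2-en-1-yl)-5-(triisopropylsilyloxy)phenoxy]methyl}oxirane
Product: 14 (2R)-1-[2,2-dimethyl-5-(triisopropylsilyloxy)-2H-chromen-8-yl]-3-[3-methoxy-4-(3-methylbut-2-en-1-yl)-5-(triisopropylsilyloxy)phenoxy]propan-2-ol, via arylmagnesium bromide 13 (not isolated)
Conditions: 12, Mg turnings, THF, 50 °C; then CuI (10 mol%), 8, THF, −30 → 0 °C; aqueous work-up
Reagents that add atoms: none
Why: Copper-catalysed opening of a terminal epoxide by an aryl Grignard reagent occurs at the CH2 terminus, so the carbinol centre keeps the configuration of 8 and is R.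

**Step 10**
Reactants: 14 (2R)-1-[2,2-dimethyl-5-(triisopropylsilyloxy)-2H-chromen-8-yl]-3-[3-methoxy-4-(3-methylbut-2-en-1-yl)-5-(triisopropylsilyloxy)phenoxy]propan-2-ol
Product: 17 (3R)-3-[2,2-dimethyl-5-(triisopropylsilyloxy)-2H-chromen-8-yl]-5-methoxy-6-(3-methylbut-2-en-1-yl)-7-(triisopropylsilyloxy)chromane, via secondary triflate 15 (not isolated), via spiro phenonium ion 16 (not isolated)
Conditions: Tf2O (1.2 equiv), 2,6-di-tert-butyl-4-methylpyridine (DTBMP, 3 equiv), CH2Cl2 (0.01 M), −78 → 0 °C
Reagents that add atoms: none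
Why: Proposed new method: Tf2O converts the carbinol into triflate 15, which ionises with anchimeric assistance of ring B (C1' attacks C3 anti to the leaving group) to the spiro[2.5]octadienyl cation 16, and C4a of ring A then opens the spirocyclopropane at its CH2 carbon (C4), so that ring B ends on C3 and the new C4–C4a bond closes ring C; the closest known reaction types are the stereospecific 1,2-aryl shifts of β-aryl sulfonates through phenonium ions, the Friedel–Crafts trapping of phenonium ions by arenes, and the 6-endo epoxide–arene cyclisation of aryl glycidyl ethers to chroman-3-ols. Ring C closes in the 6-endo mode with respect to the three-membered ring (attack on the distal, primary carbon), which should beat 5-exo attack on C3 because an arene π-nucleophile on the two-atom O–CH2 tether cannot reach C3 without strain, C3 is secondary and inductively deactivated by the C2–O bond, and five-ring Friedel–Crafts closure is the slower ring size. The only stereocentre, C3, is controlled by the carbinol centre of 14: it is inverted once when ring B participates and no bond to C3 changes afterwards, so (R)-14 gives (3R)-17, and return of triflate to either carbon of 16 only regenerates the same ion. Site selectivity on ring A (C4a against C8) is secured by the OTIPS group at C7, which the neighbouring prenyl group pushes towards C8, whereas C4a is flanked only by OMe and is para to the silyloxy donor. Ionisation is made easy by the oxygens at C2' and C4' of ring B, and the prenyl group, the chromene and the silyl ethers are protected by the hindered base, which takes up TfOH and deprotonates the Wheland intermediate at or below 0 °C.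

**Step 11**
Reactants: 17 (3R)-3-[2,2-dimethyl-5-(triisopropylsilyloxy)-2H-chromen-8-yl]-5-methoxy-6-(3-methylbut-2-en-1-yl)-7-(triisopropylsilyloxy)chromane
Product: 18 (3R)-3-(5-hydroxy-2,2-dimethyl-2H-chromen-8-yl)-5-methoxy-6-(3-methylbut-2-en-1-yl)chroman-7-ol (CNP0119857.1)
Conditions: TBAF (2.5 equiv), AcOH (2.5 equiv), THF, 0 °C → rt
Reagents that add atoms: none
Why: Buffered fluoride desilylation removes both aryl TIPS ethers without acid, so the ortho-prenylphenol, the chromene and the C3 stereocentre should not be affected.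

**Compound list**
1 | 5-methoxyresorcinol | COc1cc(O)cc(O)c1 | starting material
2 | 1-methoxy-3,5-bis(triisopropylsilyloxy)benzene | COc1cc(O[Si](C(C)C)(C(C)C)C(C)C)cc(O[Si](C(C)C)(C(C)C)C(C)C)c1 | intermediate
3 | 2-bromo-1-methoxy-3,5-bis(triisopropylsilyloxy)benzene | COc1cc(O[Si](C(C)C)(C(C)C)C(C)C)cc(O[Si](C(C)C)(C(C)C)C(C)C)c1Br | intermediate
4 | [2-methoxy-4,6-bis(triisopropylsilyloxy)phenyl]lithium | COc1cc(O[Si](C(C)C)(C(C)C)C(C)C)cc(O[Si](C(C)C)(C(C)C)C(C)C)c1[Li] | intermediate
5 | 1-methoxy-2-(3-methylbut-2-en-1-yl)-3,5-bis(triisopropylsilyloxy)benzene | COc1cc(O[Si](C(C)C)(C(C)C)C(C)C)cc(O[Si](C(C)C)(C(C)C)C(C)C)c1CC=C(C)C | intermediate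
6 | 3-methoxy-4-(3-methylbut-2-en-1-yl)-5-(triisopropylsilyloxy)phenol | COc1cc(O)cc(O[Si](C(C)C)(C(C)C)C(C)C)c1CC=C(C)C | intermediate
7 | (R)-glycidyl 3-nitrobenzenesulfonate | O=S(=O)(OC[C@H]1CO1)c1cccc([N+](=O)[O-])c1 | starting material
8 | (2R)-2-{[3-methoxy-4-(3-methylbut-2-en-1-yl)-5-(triisopropylsilyloxy)phenoxy]methyl}oxirane | COc1cc(OC[C@H]2CO2)cc(O[Si](C(C)C)(C(C)C)C(C)C)c1CC=C(C)C | intermediate
9 | 4-bromoresorcinol | Oc1ccc(Br)c(O)c1 | starting material
10 | 2-bromo-5-(triisopropylsilyloxy)phenol | Oc1cc(O[Si](C(C)C)(C(C)C)C(C)C)ccc1Br | intermediate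
11 | 1-bromo-2-[(2-methylbut-3-yn-2-yl)oxy]-4-(triisopropylsilyloxy)benzene | C#CC(C)(C)Oc1cc(O[Si](C(C)C)(C(C)C)C(C)C)ccc1Br | intermediate
12 | 8-bromo-2,2-dimethyl-5-(triisopropylsilyloxy)-2H-chromene | CC1(C)C=Cc2c(O[Si](C(C)C)(C(C)C)C(C)C)ccc(Br)c2O1 | intermediate
13 | [2,2-dimethyl-5-(triisopropylsilyloxy)-2H-chromen-8-yl]magnesium bromide | CC1(C)C=Cc2c(O[Si](C(C)C)(C(C)C)C(C)C)ccc([Mg]Br)c2O1 | intermediate
14 | (2R)-1-[2,2-dimethyl-5-(triisopropylsilyloxy)-2H-chromen-8-yl]-3-[3-methoxy-4-(3-methylbut-2-en-1-yl)-5-(triisopropylsilyloxy)phenoxy]propan-2-ol | CC1(C)C=Cc2c(O[Si](C(C)C)(C(C)C)C(C)C)ccc(C[C@@H](O)COc3cc(OC)c(CC=C(C)C)c(O[Si](C(C)C)(C(C)C)C(C)C)c3)c2O1 | intermediate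
15 | (2R)-1-[2,2-dimethyl-5-(triisopropylsilyloxy)-2H-chromen-8-yl]-3-[3-methoxy-4-(3-methylbut-2-en-1-yl)-5-(triisopropylsilyloxy)phenoxy]propan-2-yl trifluoromethanesulfonate | CC1(C)C=Cc2c(O[Si](C(C)C)(C(C)C)C(C)C)ccc(C[C@@H](OS(=O)(=O)C(F)(F)F)COc3cc(OC)c(CC=C(C)C)c(O[Si](C(C)C)(C(C)C)C(C)C)c3)c2O1 | intermediate
16 | spiro phenonium ion (ring B spiro-fused at C1' to the C3–C4 cyclopropane, drawn as its C4' oxocarbenium form) as triflate | CC(C)[Si](C(C)C)(C(C)C)[O+]=C1C=CC2(C[C@H]2COc3cc(OC)c(CC=C(C)C)c(O[Si](C(C)C)(C(C)C)C(C)C)c3)C4=C1C=CC(C)(C)O4.[O-]S(=O)(=O)C(F)(F)F | intermediate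
17 | (3R)-3-[2,2-dimethyl-5-(triisopropylsilyloxy)-2H-chromen-8-yl]-5-methoxy-6-(3-methylbut-2-en-1-yl)-7-(triisopropylsilyloxy)chromane | COc1c(CC=C(C)C)c(O[Si](C(C)C)(C(C)C)C(C)C)cc2c1C[C@H](c1ccc(O[Si](C(C)C)(C(C)C)C(C)C)c3c1OC(C)(C)C=C3)CO2 | intermediate
18 | (3R)-3-(5-hydroxy-2,2-dimethyl-2H-chromen-8-yl)-5-methoxy-6-(3-methylbut-2-en-1-yl)chroman-7-ol | COc1c(CC=C(C)C)c(O)cc2c1C[C@H](c1ccc(O)c3c1OC(C)(C)C=C3)CO2 | target

**Count**
Total steps: 11. Longest linear sequence: 8 steps (steps 1–5, 9, 10, 11).

**Steps most likely to fail**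

Step 10. The phenonium ion may be opened at C3 instead of C4 (five-ring closure), ring A may attack through C8, or ionisation may be diverted by participation of the pyran oxygen of ring B or by a hydride shift; each of these would lose the isoflavan skeleton. The fallback sets out from phenol 6 and Grignard reagent 13 and comes back at 17, using only known reaction types and no cation.
- Copper-catalysed carbomagnesiation of prop-2-yn-1-ol (pre-deprotonated with i-PrMgCl; CuI, THF) with 13 should give 2-[2,2-dimethyl-5-(triisopropylsilyloxy)-2H-chromen-8-yl]prop-2-en-1-ol F1.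
- Ortho-bromination of 6 (NBS, CH2Cl2, −78 °C) between OH and OMe should give 2-bromo-3-methoxy-4-(3-methylbut-2-en-1-yl)-5-(triisopropylsilyloxy)phenol F2.
- Mitsunobu etherification of F2 with F1 (PPh3, DIAD, THF) should give the aryl 2-arylallyl ether F3.
- Enantioselective copper–boryl protoboration of the 1,1-disubstituted styrene (CuCl, chiral N-heterocyclic carbene, NaOt-Bu, B2pin2, MeOH, THF) should give the β-stereogenic primary pinacol boronate F4, with the ligand enantiomer chosen for R.
- Intramolecular B-alkyl Suzuki–Miyaura coupling (Pd(OAc)2, RuPhos, K3PO4, toluene/H2O) then forms the C4–C4a bond and delivers 17.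

Step 4. Discrimination between the two aryl silyl ethers may be poor, leading to over-desilylation or cleavage of the wrong group. The fallback sets out from 5 and comes back at 8.
- Both silyl groups are removed (TBAF in excess, THF) to give 5-methoxy-4-(3-methylbut-2-en-1-yl)benzene-1,3-diol F5.
- The less hindered hydroxyl, para to the prenyl group, is alkylated with 7 (1.0 equiv, K2CO3, acetone) to give 3-methoxy-2-(3-methylbut-2-en-1-yl)-5-[(2R)-oxiran-2-ylmethoxy]phenol F6.
- The remaining hindered phenol is silylated (TIPSCl, imidazole, DMF, 40 °C) to give 8.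

Step 3. The ortho-lithiated aryl silyl ether may undergo oxygen-to-carbon silyl migration or be protonated before it is trapped, and allylation may occur at the γ-terminus to give the reverse-prenyl isomer. The fallback sets out from 3 and comes back at 5 without an aryllithium: Suzuki–Miyaura coupling of 3 with 3-methylbut-2-enylboronic acid pinacol ester (Pd(OAc)2, a bulky biarylphosphine, K3PO4, THF/H2O) under conditions known to favour the linear prenyl arene should give 5 directly.

**Further compounds**
F1 | step 10 | 2-[2,2-dimethyl-5-(triisopropylsilyloxy)-2H-chromen-8-yl]prop-2-en-1-ol | C=C(CO)c1ccc(O[Si](C(C)C)(C(C)C)C(C)C)c2c1OC(C)(C)C=C2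
F2 | step 10 | 2-bromo-3-methoxy-4-(3-methylbut-2-en-1-yl)-5-(triisopropylsilyloxy)phenol | COc1c(Br)c(O)cc(O[Si](C(C)C)(C(C)C)C(C)C)c1CC=C(C)C
F3 | step 10 | 8-{3-[2-bromo-3-methoxy-4-(3-methylbut-2-en-1-yl)-5-(triisopropylsilyloxy)phenoxy]prop-1-en-2-yl}-2,2-dimethyl-5-(triisopropylsilyloxy)-2H-chromene | C=C(COc1cc(O[Si](C(C)C)(C(C)C)C(C)C)c(CC=C(C)C)c(OC)c1Br)c1ccc(O[Si](C(C)C)(C(C)C)C(C)C)c2c1OC(C)(C)C=C2
F4 | step 10 | (R)-2-{3-[2-bromo-3-methoxy-4-(3-methylbut-2-en-1-yl)-5-(triisopropylsilyloxy)phenoxy]-2-[2,2-dimethyl-5-(triisopropylsilyloxy)-2H-chromen-8-yl]propyl}-4,4,5,5-tetramethyl-1,3,2-dioxaborolane | CC1(C)OB(C[C@H](c2ccc(O[Si](C(C)C)(C(C)C)C(C)C)c3c2OC(C)(C)C=C3)COc2cc(O[Si](C(C)C)(C(C)C)C(C)C)c(CC=C(C)C)c(OC)c2Br)OC1(C)C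
F5 | step 4 | 5-methoxy-4-(3-methylbut-2-en-1-yl)benzene-1,3-diol | COc1cc(O)cc(O)c1CC=C(C)C
F6 | step 4 | 3-methoxy-2-(3-methylbut-2-en-1-yl)-5-[(2R)-oxiran-2-ylmethoxy]phenol | COc1cc(OC[C@H]2CO2)cc(O)c1CC=C(C)C
F0 | step 3 | none | none
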